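## Retrosynthetic overview

1. Target 24 ⇐ 9‑O‑acylation and C11 methylenation (Mannich, then elimination) of the saturated tricyclic hydroxy lactone 20.
2. Ring A (oxepane O–C5–C4–C3–C2–C1–C10) is closed last, by RCM at C2=C3 and hydrogenation. Ring B (oxepane O–C5–C6–C7–C8–C9–C10) is closed just before, by stereospecific 7‑endo opening of a 9,10‑epoxide by the C5 hydroxyl (sets C9 and C10).
3. C4/C5 come from a Brown anti‑crotylation of aldehyde 15; C5 is reached by one‑carbon homologation at C6.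
4. The key C7–C8 bond and ring C (γ‑lactone, formed first) come from an intermolecular Evans syn‑aldol of succinate imide 9 (fragment 1: C6, C7, C11, C12) with dienal 6 (fragment 2: C8, C9, C10, C14, C1, C2), then lactonisation.
5. Ring order: C (lactone) → B → A.

Assumption: germacranolide‑type locants are used as labels (C1–C10 perimeter, C11–C13 lactone carbons, C14 = methyl on C10, C15 = methyl on C4; lactone O on C8, ether O between C5 and C10, ester O on C9); with them the target is (4S,5R,7R,8R,9S,10R).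

## Route

Step 1
Reactants: 1 allyl bromide; 2 ethynylmagnesium bromide
Product: 3 pent-1-en-4-yne
Conditions: CuCl (5 mol%), THF, 0 → 40 °C; fractional distillation
Reagents that add atoms: none
Why: Copper‑catalysed coupling of the acetylide Grignard reagent with the allylic bromide gives the skipped enyne and keeps the terminal alkyne C–H for the next step.

Step 2
Reactants: 3 pent-1-en-4-yne
Product: 5 (2E)-3-methylhexa-2,5-dien-1-ol, via alkenylalane 4 (not isolated)
Conditions: Me3Al, Cp2ZrCl2 (20 mol%), CH2Cl2, 0 °C → rt; then n-BuLi, THF, −78 °C; (CH2O)n, −78 °C → rt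
Reagents that add atoms: trimethylaluminium C[Al](C)C; paraformaldehyde (as formaldehyde) C=O
Why: Negishi zirconium‑catalysed carboalumination adds methyl and aluminium syn across the alkyne (methyl to the internal carbon), and hydroxymethylation of the alanate with retention fixes the (E)‑trisubstituted C9=C10 alkene.

Step 3
Reactants: 5 (2E)-3-methylhexa-2,5-dien-1-ol
Product: 6 (2E)-3-methylhexa-2,5-dienal
Conditions: MnO2 (excess), CH2Cl2, rt
Reagents that add atoms: none
Why: Chemoselective allylic oxidation with MnO2 gives the enal without E/Z isomerisation.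

Step 4
Reactants: 7 (4R)-4-benzyl-1,3-oxazolidin-2-one; 8 methyl 4-chloro-4-oxobutanoate
Product: 9 methyl 4-[(4R)-4-benzyl-2-oxo-1,3-oxazolidin-3-yl]-4-oxobutanoate
Conditions: n-BuLi, THF, −78 °C; then 8, −78 → 0 °C
Reagents that add atoms: none
Why: N‑acylation of the lithiated oxazolidinone by the acid chloride installs the Evans auxiliary on the succinate unit.

Step 5
Reactants: 9 methyl 4-[(4R)-4-benzyl-2-oxo-1,3-oxazolidin-3-yl]-4-oxobutanoate; 6 (2E)-3-methylhexa-2,5-dienal
Product: 11 (4R)-4-benzyl-3-{[(2S,3R)-2-[(1E)-2-methylpenta-1,4-dien-1-yl]-5-oxooxolan-3-yl]carbonyl}-1,3-oxazolidin-2-one, via syn-aldol adduct 10 (not isolated)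
Conditions: Bu2BOTf, iPr2NEt, CH2Cl2, −78 → 0 °C; 6, −78 → 0 °C; pH 7 buffer, H2O2, MeOH; then PPTS (cat.), CH2Cl2, rt
Reagents that add atoms: none
Why: Evans syn‑aldol: the (Z)‑boron enolate of the imide (formed selectively over the ester) adds through a Zimmerman–Traxler chair on the face away from the benzyl group, setting C7 and C8 in the 7,8‑syn sense, and the γ‑hydroxy ester then lactonises to the trans‑disubstituted ring C.

Step 6
Reactants: 11 lactone imide
Product: 12 (4S,5S)-4-(hydroxymethyl)-5-[(1E)-2-methylpenta-1,4-dien-1-yl]oxolan-2-one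
Conditions: NaBH4, THF/H2O (4:1), 0 °C → rt
Reagents that add atoms: none
Why: Borohydride reduces the activated N‑acyl imide chemoselectively to the primary alcohol, leaving the less electrophilic γ‑lactone and releasing the auxiliary.

Step 7
Reactants: 12 hydroxymethyl lactone
Product: 13 (2S,3R)-2-[(1E)-2-methylpenta-1,4-dien-1-yl]-5-oxooxolane-3-carbaldehyde
Conditions: Dess–Martin periodinane, CH2Cl2, 0 °C → rt
Reagents that add atoms: none
Why: Dess–Martin oxidation under non‑basic conditions gives the α‑branched aldehyde without touching C7, whose trans arrangement is also the thermodynamic one.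

Step 8
Reactants: 13 formyl lactone
Product: 15 2-[(2R,3R)-2-[(1E)-2-methylpenta-1,4-dien-1-yl]-5-oxooxolan-3-yl]acetaldehyde, via enol ether 14 (not isolated)
Conditions: Ph3P(CH2OMe)Cl, KN(SiMe3)2, THF, 0 °C; 13, −78 → 0 °C; then 1 M HCl, THF, rt
Reagents that add atoms: (methoxymethyl)triphenylphosphonium chloride COC[P+](c1ccccc1)(c1ccccc1)c1ccccc1.[Cl-]; water O
Why: Wittig methoxymethylenation followed by enol‑ether hydrolysis is a one‑carbon homologation that places the aldehyde on C5; elimination of the ring oxygen from C8 is stereoelectronically disfavoured in the lactone and no stereocentre is touched.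

Step 9
Reactants: 15 homologated aldehyde
Product: 16 (4R,5R)-4-[(2R,3S)-2-hydroxy-3-methylpent-4-en-1-yl]-5-[(1E)-2-methylpenta-1,4-dien-1-yl]oxolan-2-one
Conditions: (E)-but-2-ene, KOtBu, n-BuLi, THF, −78 → −45 °C; (−)-Ipc2BOMe [from (+)-α-pinene], −78 °C; BF3·OEt2; 15, −78 °C; NaBO3·4H2O, THF/H2O, rt
Reagents that add atoms: (E)-but-2-ene C/C=C/C
Why: Brown crotylboration (carbonyl allylation): the (E)‑crotylborane reacts through a closed chair to give the 4,5‑anti product, and the (+)-α-pinene‑derived Ipc groups direct attack to the Si face of the aldehyde, setting C5 (R) and C4 (S) under reagent control.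

Step 10
Reactants: 16 homoallylic alcohol
Product: 17 (4R,5R)-4-[(2R,3S)-2-hydroxy-3-methylpent-4-en-1-yl]-5-[(2S,3S)-3-methyl-3-(prop-2-en-1-yl)oxiran-2-yl]oxolan-2-one
Conditions: ent-Shi ketone (1,2:4,5-di-O-isopropylidene-β-L-erythro-2,3-hexodiulo-2,6-pyranose, 30 mol%), KHSO5 (Oxone), K2CO3, Bu4NHSO4 (cat.), MeCN/(MeO)2CH2/aq. Na2B4O7 buffer (pH 10.5), 0 °C
Reagents that add atoms: potassium peroxymonosulfate (Oxone) [K+].[O-]S(=O)(=O)OO
Why: Shi asymmetric epoxidation: the chiral dioxirane epoxidises only the electron‑rich (E)‑trisubstituted alkene (terminal alkenes are inert) and, by catalyst control through the spiro transition state, gives the (9S,10S)‑epoxide.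

Step 11
Reactants: 17 epoxy alcohol
Product: 18 ring-B hydroxy ether (4S,5R,7R,8R,9S,10R): trans-fused γ-lactone/oxepane with (S)-but-3-en-2-yl on C5, methyl plus allyl on C10 and OH on C9
Conditions: CSA (10 mol%), CH2Cl2, 0 °C → rt
Reagents that add atoms: none
Why: Acid‑catalysed intramolecular epoxide opening (7‑endo): the C5 hydroxyl attacks the tertiary, cation‑stabilising C10 with inversion (C9 is deactivated by the adjacent lactone C–O), closing ring B with C10 (R) and leaving 9‑OH with retention (S).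

Step 12
Reactants: 18 ring-B hydroxy ether
Product: 19 (4S,5R,7R,8R,9S,10R)-5,10-epoxy-9-hydroxy-13-norgermacr-2Z-en-8,12-olide
Conditions: second-generation Grubbs catalyst RuCl2(=CHPh)(PCy3)(H2IMes) (10 mol%), CH2Cl2 (2 mM), 40 °C
Reagents that add atoms: none
Why: Ring‑closing metathesis of the two cis‑disposed terminal alkenes on C5 and C10 closes ring A as a cycloheptene (C2=C3), helped by the quaternary C10 and driven by loss of ethene.

Step 13
Reactants: 19 tricyclic alkene
Product: 20 (4S,5R,7R,8R,9S,10R)-5,10-epoxy-9-hydroxy-13-norgermacran-8,12-olide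
Conditions: H2 (1 atm), 10% Pd/C, EtOAc, rt
Reagents that add atoms: none
Why: Heterogeneous catalytic hydrogenation saturates the ring alkene and creates no stereocentre.

Step 14
Reactants: 20 saturated hydroxy lactone
Product: 21 13-(dimethylamino)-(4S,5R,7R,8R,9S,10R)-5,10-epoxy-9-hydroxygermacran-8,12-olide (C11 epimers)
Conditions: LiN(iPr)2 (2.3 equiv), THF, −78 °C (inverse addition); Me2N=CH2+ I− (3 equiv), −78 → 0 °C
Reagents that add atoms: N,N-dimethylmethyleneiminium iodide (Eschenmoser's salt) C=[N+](C)C.[I-]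
Why: Mannich‑type aminomethylation of the lactone lithium enolate (alkoxide/enolate dianion) installs C13; the new C11 centre is destroyed in the next step.

Step 15
Reactants: 21 Mannich base
Product: 23 (4S,5R,7R,8R,9S,10R)-5,10-epoxy-9-hydroxygermacr-11(13)-en-8,12-olide, via ammonium iodide 22 (not isolated)
Conditions: MeI, MeOH/CH2Cl2, rt; then aq. NaHCO3, CH2Cl2, rt
Reagents that add atoms: none
Why: N‑quaternisation followed by Hofmann‑type (E1cB) elimination of trimethylamine gives the exocyclic α‑methylene lactone.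

Step 16
Reactants: 23 α-methylene hydroxy lactone
Product: 24 (4S,5R,7R,8R,9S,10R)-5,10-epoxy-9-(3-methylbutanoyloxy)germacr-11(13)-en-8,12-olide (CNP0274454.1)
Conditions: (iBuCO)2O, DMAP, Et3N, CH2Cl2, rt
Reagents that add atoms: 3-methylbutanoic anhydride CC(C)CC(=O)OC(=O)CC(C)C
Why: DMAP‑catalysed acylation of the secondary C9 alcohol proceeds with retention and gives the target.

## Compound list

1 | allyl bromide (3-bromoprop-1-ene) | C=CCBr | starting material
2 | ethynylmagnesium bromide | C#C[Mg]Br | starting material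
3 | pent-1-en-4-yne | C=CCC#C | intermediate
4 | dimethyl[(1E)-2-methylpenta-1,4-dien-1-yl]alumane (not isolated) | C[Al](C)/C=C(/CC=C)C | intermediate
5 | (2E)-3-methylhexa-2,5-dien-1-ol | OC/C=C(/CC=C)C | intermediate
6 | (2E)-3-methylhexa-2,5-dienal | O=C/C=C(/CC=C)C | intermediate
7 | (4R)-4-benzyl-1,3-oxazolidin-2-one | O=C1N[C@H](Cc2ccccc2)CO1 | starting material
8 | methyl 4-chloro-4-oxobutanoate | COC(=O)CCC(Cl)=O | starting material
9 | methyl 4-[(4R)-4-benzyl-2-oxo-1,3-oxazolidin-3-yl]-4-oxobutanoate | COC(=O)CCC(=O)N1[C@H](Cc2ccccc2)COC1=O | intermediate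
10 | methyl (3R,4S,5E)-3-[(4R)-4-benzyl-2-oxo-1,3-oxazolidine-3-carbonyl]-4-hydroxy-6-methylnona-5,8-dienoate (not isolated) | COC(=O)C[C@@H](C(=O)N1[C@H](Cc2ccccc2)COC1=O)[C@@H](O)/C=C(/CC=C)C | intermediate
11 | (4R)-4-benzyl-3-{[(2S,3R)-2-[(1E)-2-methylpenta-1,4-dien-1-yl]-5-oxooxolan-3-yl]carbonyl}-1,3-oxazolidin-2-one | O=C1C[C@@H](C(=O)N2[C@H](Cc3ccccc3)COC2=O)[C@H](/C=C(/CC=C)C)O1 | intermediate
12 | (4S,5S)-4-(hydroxymethyl)-5-[(1E)-2-methylpenta-1,4-dien-1-yl]oxolan-2-one | O=C1C[C@@H](CO)[C@H](/C=C(/CC=C)C)O1 | intermediate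
13 | (2S,3R)-2-[(1E)-2-methylpenta-1,4-dien-1-yl]-5-oxooxolane-3-carbaldehyde | O=C1C[C@@H](C=O)[C@H](/C=C(/CC=C)C)O1 | intermediate
14 | (4S,5R)-4-(2-methoxyethenyl)-5-[(1E)-2-methylpenta-1,4-dien-1-yl]oxolan-2-one, E/Z mixture (not isolated) | O=C1C[C@@H](C=COC)[C@H](/C=C(/CC=C)C)O1 | intermediate
15 | 2-[(2R,3R)-2-[(1E)-2-methylpenta-1,4-dien-1-yl]-5-oxooxolan-3-yl]acetaldehyde | O=C1C[C@@H](CC=O)[C@H](/C=C(/CC=C)C)O1 | intermediate
16 | (4R,5R)-4-[(2R,3S)-2-hydroxy-3-methylpent-4-en-1-yl]-5-[(1E)-2-methylpenta-1,4-dien-1-yl]oxolan-2-one | O=C1C[C@@H](C[C@@H](O)[C@@H](C)C=C)[C@H](/C=C(/CC=C)C)O1 | intermediate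
17 | (4R,5R)-4-[(2R,3S)-2-hydroxy-3-methylpent-4-en-1-yl]-5-[(2S,3S)-3-methyl-3-(prop-2-en-1-yl)oxiran-2-yl]oxolan-2-one | O=C1C[C@@H](C[C@@H](O)[C@@H](C)C=C)[C@H]([C@@H]2O[C@@]2(C)CC=C)O1 | intermediate
18 | ring-B hydroxy ether (4S,5R,7R,8R,9S,10R): trans-fused γ-lactone/oxepane, (S)-but-3-en-2-yl on C5, methyl and allyl on C10, OH on C9 | O=C1C[C@H]2C[C@H]([C@@H](C)C=C)O[C@](C)(CC=C)[C@@H](O)[C@@H]2O1 | intermediate
19 | (4S,5R,7R,8R,9S,10R)-5,10-epoxy-9-hydroxy-13-norgermacr-2Z-en-8,12-olide | O=C1C[C@H]2C[C@H]3O[C@](C)(C/C=C\[C@@H]3C)[C@@H](O)[C@@H]2O1 | intermediate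
20 | (4S,5R,7R,8R,9S,10R)-5,10-epoxy-9-hydroxy-13-norgermacran-8,12-olide | O=C1C[C@H]2C[C@H]3O[C@](C)(CCC[C@@H]3C)[C@@H](O)[C@@H]2O1 | intermediate
21 | 13-(dimethylamino)-(4S,5R,7R,8R,9S,10R)-5,10-epoxy-9-hydroxygermacran-8,12-olide (C11 epimers) | CN(C)CC1C(=O)O[C@@H]2[C@@H]1C[C@H]1O[C@](C)(CCC[C@@H]1C)[C@H]2O | intermediate
22 | trimethylammonium iodide of 21 (not isolated) | C[N+](C)(C)CC1C(=O)O[C@@H]2[C@@H]1C[C@H]1O[C@](C)(CCC[C@@H]1C)[C@H]2O.[I-] | intermediate
23 | (4S,5R,7R,8R,9S,10R)-5,10-epoxy-9-hydroxygermacr-11(13)-en-8,12-olide | C=C1C(=O)O[C@@H]2[C@@H]1C[C@H]1O[C@](C)(CCC[C@@H]1C)[C@H]2O | intermediate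
24 | (4S,5R,7R,8R,9S,10R)-5,10-epoxy-9-(3-methylbutanoyloxy)germacr-11(13)-en-8,12-olide (CNP0274454.1) | C=C1C(=O)O[C@@H]2[C@@H]1C[C@H]1O[C@](C)(CCC[C@@H]1C)[C@H]2OC(=O)CC(C)C | target

## Step count and risks

Total: 16 steps. Longest linear sequence: 15 steps (steps 1–3 and 5–16; step 4 is a one‑step branch).

Most likely to fail:

Step 8. Aldehyde 13 is a β‑acyloxy, α‑branched aldehyde that must survive a basic ylide. The fallback sets out from 11 and avoids both 13 and the ylide by an Arndt–Eistert homologation. LiOH/H2O2 (THF/H2O, 0 °C) removes the auxiliary to give the carboxylic acid F1. (COCl)2 with cat. DMF gives the acid chloride F2, and CH2N2 (Et2O, 0 °C) gives the diazoketone F3. Wolff rearrangement (PhCO2Ag cat., Et3N, EtSH, THF; retention at C7) gives the S‑ethyl thioester F4. Fukuyama reduction (Et3SiH, 10% Pd/C, acetone) then delivers aldehyde 15, where the route is rejoined.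

Step 11. 6‑exo attack of the C5 hydroxyl at C9 could compete with the wanted 7‑endo attack at C10. The fallback sets out from 16 and reverses the ring order. RCM of 16 (second-generation Grubbs catalyst, high dilution) gives the ten‑membered carbocyclic diene lactone F5. Epoxidation with the ent-Shi ketone gives the 9,10‑epoxide F6. CSA then triggers transannular attack of 5‑OH on C10 with inversion, the medium ring holding O5 over C10, and this gives 19 directly.

Step 12. RCM has to form an oxygen‑bridged bicycle. The fallback sets out from 18 and closes ring A by carbonyl coupling instead. TESOTf/2,6‑lutidine gives the 9‑O‑triethylsilyl ether F7. Ozonolysis (O3, CH2Cl2, −78 °C; PPh3) gives the dialdehyde F8. Intramolecular McMurry coupling (TiCl3(DME)1.5, Zn(Cu), DME, reflux) gives the cycloheptene silyl ether F9. HF·pyridine removes the silyl group and returns 19.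

Further compounds

F1 | step 8 | (2S,3R)-2-[(1E)-2-methylpenta-1,4-dien-1-yl]-5-oxooxolane-3-carboxylic acid | O=C1C[C@@H](C(=O)O)[C@H](/C=C(/CC=C)C)O1
F2 | step 8 | (2S,3R)-2-[(1E)-2-methylpenta-1,4-dien-1-yl]-5-oxooxolane-3-carbonyl chloride | O=C1C[C@@H](C(=O)Cl)[C@H](/C=C(/CC=C)C)O1
F3 | step 8 | (4R,5S)-4-(2-diazoacetyl)-5-[(1E)-2-methylpenta-1,4-dien-1-yl]oxolan-2-one | O=C1C[C@@H](C(=O)C=[N+]=[N-])[C@H](/C=C(/CC=C)C)O1
F4 | step 8 | S-ethyl 2-[(2R,3S)-2-[(1E)-2-methylpenta-1,4-dien-1-yl]-5-oxooxolan-3-yl]ethanethioate | O=C1C[C@@H](CC(=O)SCC)[C@H](/C=C(/CC=C)C)O1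
F5 | step 11 | (4S,5R,7R,8R)-5-hydroxy-13-norgermacra-1(10)E,2Z-dien-8,12-olide | O=C1C[C@H]2C[C@@H](O)[C@@H](C)/C=C\C/C(C)=C/[C@@H]2O1
F6 | step 11 | (4S,5R,7R,8R,9S,10S)-9,10-epoxy-5-hydroxy-13-norgermacr-2Z-en-8,12-olide | O=C1C[C@H]2C[C@@H](O)[C@@H](C)/C=C\C[C@]3(C)O[C@H]3[C@@H]2O1
F7 | step 12 | 9-O-triethylsilyl ether of 18 | O=C1C[C@H]2C[C@H]([C@@H](C)C=C)O[C@](C)(CC=C)[C@@H](O[Si](CC)(CC)CC)[C@@H]2O1
F8 | step 12 | dialdehyde from ozonolysis of F7 (formyl on C4 and formylmethyl on C10) | O=C1C[C@H]2C[C@H]([C@@H](C)C=O)O[C@](C)(CC=O)[C@@H](O[Si](CC)(CC)CC)[C@@H]2O1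
F9 | step 12 | 9-O-triethylsilyl ether of 19 | O=C1C[C@H]2C[C@H]3O[C@](C)(C/C=C\[C@@H]3C)[C@@H](O[Si](CC)(CC)CC)[C@@H]2O1
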